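**Plan**
1. Numbering used: lactone carbonyl C1, C2 (Me), C3 (ketone), C4 (OH and C4'H2OH), C5, C6(Me)=C7, C8 (Me), C9, C10 (=CH2), C11=C12 (C12'H2OH), C13 (Et, ring oxygen). The C3 ketone bonded to the fully substituted C4 carbinol is an acyloin inside the 14-membered lactone ring. It is the retron of a crossed benzoin union of a C3 aldehyde (acyl anion) with a C4 α-silyloxy ketone, and this event closes the ring.
2. Retrosynthetic cuts, in order: C3–C4 (ring), C1–O13 (ester), C12–C13 (enyne plus propanal), C10–C11 (alkenyl–alkynyl coupling), C4–C5 (glycolate alkylation), C6=C7 (Wittig), C8–C9 (auxiliary alkylation).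
3. Forward: the C4'–C10 chain is grown linearly from an oxazolidinone alkylation, extended to the enyne and the 2-substituted diene, esterified at O13 with the C1–C3 acid and oxidised to the seco keto-aldehyde; the only ring is closed last.
4. Stereochemistry: C8 from the Evans alkylation; C13 from a CBS reduction; quaternary C4 from the chiral carbene catalyst in the ring closure; C2 by equilibration between its two carbonyls; 6E from the stabilised ylide; 11E from syn addition across the alkyne.

Key step: step 19

Assumption: C2 lies between the lactone and ketone carbonyls and is configurationally labile; the 2R configuration of the target is taken to be the thermodynamically preferred one on the macrocycle, so it is reached by equilibration however the centre is introduced.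
Remark: the carbinol carbon that becomes the C4 ketone is carried as both epimers (drawn without configuration) from the glycolate alkylation to the double oxidation, which erases it. TBS = tert-butyldimethylsilyl, TES = triethylsilyl.

Step 1
Reactants: 1 (R)-4-benzyl-3-propanoyl-1,3-oxazolidin-2-one; 2 2,3-dibromoprop-1-ene
Product: 3 (R)-4-benzyl-3-[(2S)-4-bromo-2-methylpent-4-enoyl]-1,3-oxazolidin-2-one
Conditions: NaN(SiMe3)2, THF, −78 °C; then 2, −78 to −45 °C
Reagents that add atoms: none
Why: Evans asymmetric alkylation, in which the chelated Z-sodium enolate is alkylated (SN2 at the allylic bromide) on the face opposite the benzyl group, which sets the C8 methyl centre as S.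

Step 2
Reactants: 3
Product: 4 (2S)-4-bromo-2-methylpent-4-en-1-ol
Conditions: LiBH4, MeOH (1 equiv), Et2O, 0 °C
Reagents that add atoms: none
Why: Reductive cleavage of the N-acyl oxazolidinone by borohydride should give the primary alcohol and the recoverable auxiliary without touching the α-stereocentre or the vinyl bromide.

Step 3
Reactants: 4; 5 ethyl 2-(triphenyl-λ5-phosphanylidene)propanoate
Product: 7 ethyl (2E,4S)-6-bromo-2,4-dimethylhepta-2,6-dienoate, via aldehyde 6 (not isolated)
Conditions: Dess–Martin periodinane, 5 (2.5 equiv), CH2Cl2, 0 °C to rt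
Reagents that add atoms: none
Why: Dess–Martin oxidation in the presence of the stabilised ylide (in situ Wittig olefination) traps the epimerisable α-methyl aldehyde as it forms and should give the E-trisubstituted C6=C7 bond, as is usual for stabilised ylides.

Step 4
Reactants: 7
Product: 8 (2E,4S)-6-bromo-2,4-dimethylhepta-2,6-dien-1-ol
Conditions: i-Bu2AlH, CH2Cl2, −78 °C; Rochelle salt work-up
Reagents that add atoms: none
Why: 1,2-Reduction of the enoate by the aluminium hydride should give the allylic alcohol without conjugate reduction or loss of the vinyl bromide.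

Step 5
Reactants: 8
Product: 9 (2E,4S)-1,6-dibromo-2,4-dimethylhepta-2,6-diene
Conditions: CBr4, PPh3, CH2Cl2, 0 °C
Reagents that add atoms: carbon tetrabromide, BrC(Br)(Br)Br
Why: Appel bromination converts the primary allylic alcohol into the bromide by SN2 displacement of the oxyphosphonium, so no allylic transposition is expected.

Step 6
Reactants: 9; 10 2,2-dimethyl-1,3-dioxolan-4-one
Product: 11 5-[(2E,4S)-6-bromo-2,4-dimethylhepta-2,6-dien-1-yl]-2,2-dimethyl-1,3-dioxolan-4-one (both epimers at the ring carbon)
Conditions: LiN(i-Pr)2, THF, −78 °C, 10 min; then 9, DMPU, −78 to −40 °C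
Reagents that add atoms: none
Why: Enolate alkylation of the glycolic acid acetonide by the reactive allylic bromide (SN2) forms the C4–C5 bond; the new carbinol centre is formed unselectively, which is harmless because it becomes the C4 ketone in step 18.

Step 7
Reactants: 11
Product: 12 (2RS,4E,6S)-8-bromo-4,6-dimethylnona-4,8-diene-1,2-diol
Conditions: LiBH4, THF/MeOH, 0 °C to rt
Reagents that add atoms: none
Why: Hydride reduction of the lactone-acetal opens the dioxolanone to the 1,2-diol (the released acetone is reduced by the excess hydride) and leaves both alkenes and the vinyl bromide untouched.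

Step 8
Reactants: 12
Product: 13 (2RS,4E,6S)-8-bromo-1-(tert-butyldimethylsilyloxy)-4,6-dimethylnona-4,8-dien-2-ol
Conditions: TBSCl (1.05 equiv), imidazole, CH2Cl2, −20 to 0 °C
Reagents that add atoms: tert-butyldimethylsilyl chloride, CC(C)(C)[Si](C)(C)Cl
Why: Silylation with the bulky chlorosilane is selective for the primary hydroxyl of a 1,2-diol, which installs the permanent C4' protecting group.

Step 9
Reactants: 13
Product: 14 (2RS,4E,6S)-8-bromo-1-(tert-butyldimethylsilyloxy)-4,6-dimethyl-2-(triethylsilyloxy)nona-4,8-diene
Conditions: TESCl, imidazole, CH2Cl2, 0 °C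
Reagents that add atoms: triethylsilyl chloride, CC[Si](Cl)(CC)CC
Why: Silylation of the remaining secondary hydroxyl as the more labile triethylsilyl ether gives a temporary group that can later be removed beside the two primary TBS ethers.

Step 10
Reactants: 14; 15 tert-butyldimethyl(prop-2-yn-1-yloxy)silane
Product: 16 (2RS,4E,6S)-1,11-bis(tert-butyldimethylsilyloxy)-4,6-dimethyl-8-methylidene-2-(triethylsilyloxy)undec-4-en-9-yne
Conditions: Pd(PPh3)4 (5 mol %), CuI (10 mol %), i-Pr2NH, THF, rt to 40 °C
Reagents that add atoms: none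
Why: Sonogashira coupling of the 2-bromoalkene with the terminal alkyne forms the C10–C11 bond and the 1,3-enyne under conditions that leave the silyl ethers alone.

Step 11
Reactants: 16; 17 propanal
Product: 18 (2RS,4E,6S,9E,11RS)-1-(tert-butyldimethylsilyloxy)-10-[(tert-butyldimethylsilyloxy)methyl]-4,6-dimethyl-8-methylidene-2-(triethylsilyloxy)trideca-4,9-dien-11-ol
Conditions: Ni(cod)2 (10 mol %), P(c-C5H9)3 (20 mol %), Et3B, EtOAc, 0 °C to rt
Reagents that add atoms: none
Why: Nickel-catalysed reductive coupling of a 1,3-enyne with an aldehyde: the conjugated C10 alkene directs oxidative cyclisation so that the C–C bond forms at the remote alkyne carbon C12, and syn delivery of hydrogen (from an ethyl group of Et3B by β-hydride elimination) and the carbinol carbon gives the 11E diene; C13 arises as both epimers and is corrected in steps 12 and 13.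

Step 12
Reactants: 18
Product: 19 (2RS,4E,6S,9E)-1-(tert-butyldimethylsilyloxy)-10-[(tert-butyldimethylsilyloxy)methyl]-4,6-dimethyl-8-methylidene-2-(triethylsilyloxy)trideca-4,9-dien-11-one
Conditions: Dess–Martin periodinane, pyridine, CH2Cl2, 0 °C
Reagents that add atoms: none
Why: Dess–Martin oxidation of the allylic alcohol removes the unselectively formed C13 centre and gives the enone needed for a reagent-controlled reduction.

Step 13
Reactants: 19
Product: 20 (2RS,4E,6S,9E,11S)-1-(tert-butyldimethylsilyloxy)-10-[(tert-butyldimethylsilyloxy)methyl]-4,6-dimethyl-8-methylidene-2-(triethylsilyloxy)trideca-4,9-dien-11-ol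
Conditions: (R)-1-methyl-3,3-diphenyltetrahydro-1H,3H-pyrrolo[1,2-c][1,3,2]oxazaborole (0.3 equiv), catecholborane, toluene, −78 °C
Reagents that add atoms: none
Why: Corey–Bakshi–Shibata reduction: with the α-branched dienyl group as the large and ethyl as the small substituent, the (R)-oxazaborolidine should deliver hydride to the face that gives the 13S alcohol, and catecholborane at low temperature favours 1,2-reduction and spares the alkenes.

Step 14
Reactants: 21 methyl (2R)-3-hydroxy-2-methylpropanoate
Product: 22 methyl (2R)-2-methyl-3-(triethylsilyloxy)propanoate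
Conditions: TESCl, imidazole, CH2Cl2, 0 °C
Reagents that add atoms: triethylsilyl chloride, CC[Si](Cl)(CC)CC
Why: Silylation of the primary hydroxyl gives the C3 oxygen the same temporary group as the C4 oxygen, so both can be released together.

Step 15
Reactants: 22
Product: 23 (2R)-2-methyl-3-(triethylsilyloxy)propanoic acid
Conditions: LiOH, THF/H2O, 0 °C; aq. HCl to pH 4
Reagents that add atoms: lithium hydroxide, [Li+].[OH-]
Why: Saponification of the methyl ester at low temperature should give the acid with the primary silyl ether intact; partial epimerisation at C2 would be of no consequence (see assumption).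

Step 16
Reactants: 20; 23
Product: 24 (2RS,4E,6S,9E,11S)-1-(tert-butyldimethylsilyloxy)-10-[(tert-butyldimethylsilyloxy)methyl]-4,6-dimethyl-8-methylidene-2-(triethylsilyloxy)trideca-4,9-dien-11-yl (2R)-2-methyl-3-(triethylsilyloxy)propanoate
Conditions: N,N'-dicyclohexylcarbodiimide, 4-(dimethylamino)pyridine (cat.), CH2Cl2, 0 °C to rt
Reagents that add atoms: none
Why: Steglich esterification (carbodiimide activation, acyl transfer by the aminopyridine) joins the C1–C3 unit to O13 with retention at C13, since the C–O bond of the alcohol is not broken.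

Step 17
Reactants: 24
Product: 25 (2RS,4E,6S,9E,11S)-1-(tert-butyldimethylsilyloxy)-10-[(tert-butyldimethylsilyloxy)methyl]-2-hydroxy-4,6-dimethyl-8-methylidenetrideca-4,9-dien-11-yl (2R)-3-hydroxy-2-methylpropanoate
Conditions: pyridinium p-toluenesulfonate, MeOH/CH2Cl2, 0 °C
Reagents that add atoms: none
Why: Acid-catalysed methanolysis should remove the two triethylsilyl ethers much faster than the primary TBS ethers, which frees exactly the two hydroxyls that must be oxidised.

Step 18
Reactants: 25
Product: 26 (4E,6S,9E,11S)-1-(tert-butyldimethylsilyloxy)-10-[(tert-butyldimethylsilyloxy)methyl]-4,6-dimethyl-8-methylidene-2-oxotrideca-4,9-dien-11-yl (2R)-2-methyl-3-oxopropanoate (used crude)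
Conditions: Dess–Martin periodinane (3 equiv), pyridine, CH2Cl2, 0 °C to rt
Reagents that add atoms: none
Why: Dess–Martin oxidation converts the primary and the secondary alcohol in one operation into the C3 aldehyde and the C4 ketone under buffered non-aqueous conditions that should spare the β,γ-unsaturated ketone and the formyl ester; the carbinol centre carried as a mixture is erased here.

Step 19
Reactants: 26
Product: 27 (3R,5R,7E,9S,12E,14S)-5,13-bis[(tert-butyldimethylsilyloxy)methyl]-14-ethyl-5-hydroxy-3,7,9-trimethyl-11-methylidene-1-oxacyclotetradeca-7,12-diene-2,4-dione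
Conditions: (5aS,10bR)-2-(pentafluorophenyl)-5a,10b-dihydro-4H,6H-indeno[2,1-b][1,2,4]triazolo[4,3-d][1,4]oxazin-2-ium tetrafluoroborate (30 mol %; or its enantiomer, whichever is matched with the substrate), i-Pr2NEt (30 mol %), toluene, 40 °C, syringe-pump addition of 26 to 0.002 M
Reagents that add atoms: none
Why: Proposed new method: the chiral triazolylidene adds to the C3 aldehyde and proton transfer gives the Breslow enaminol, an acyl anion equivalent that attacks the C4 ketone carbon through a hydrogen-bonded five-membered transition state, after which collapse of the adduct releases the carbene and leaves the C3 ketone next to the C4 tertiary carbinol. The closest known reactions are the enantioselective intramolecular aldehyde–ketone crossed benzoin, which closes five- and six-membered rings, and the carbene-catalysed Stetter macrocyclisation; what is new is the use of the crossed benzoin to close a macrocycle. The 14-membered lactone ring is closed in a 14-exo-trig mode, the ketone C=O remaining outside the ring. The quaternary C4 centre should be set under catalyst control, the aminoindane backbone and the N-C6F5 group leaving one face of the Breslow intermediate open to one face of the ketone, and the catalyst enantiomer that reinforces the bias of C8 and C13 towards 4R is the one to use; C2 is expected to settle under the amine base to the thermodynamic 2R epimer. The step needs donor/acceptor chemoselectivity, secured because only the aldehyde can form a Breslow intermediate and the α-silyloxy ketone is an activated acceptor, and it needs ring closure to outrun intermolecular aldehyde coupling, secured by slow addition at high dilution and the α-branched aldehyde. The weak amine base is chosen to keep C6=C7 out of conjugation with the C4 ketone until the ketone is consumed.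

Step 20
Reactants: 27
Product: 28 (3R,5R,7E,9S,12E,14S)-14-ethyl-5-hydroxy-5,13-bis(hydroxymethyl)-3,7,9-trimethyl-11-methylidene-1-oxacyclotetradeca-7,12-diene-2,4-dione (target)
Conditions: HF·pyridine, pyridine, THF, 0 °C to rt
Reagents that add atoms: none
Why: Fluoride-mediated Si–O cleavage with buffered HF·pyridine removes both primary silyl ethers under weakly acidic conditions that should leave the β-keto lactone and the tertiary acyloin intact and avoid base-induced acyl migration.

**Compound list**
1 | (R)-4-benzyl-3-propanoyl-1,3-oxazolidin-2-one | CCC(=O)N1[C@H](Cc2ccccc2)COC1=O | starting material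
2 | 2,3-dibromoprop-1-ene | C=C(Br)CBr | starting material
3 | (R)-4-benzyl-3-[(2S)-4-bromo-2-methylpent-4-enoyl]-1,3-oxazolidin-2-one | C=C(Br)C[C@H](C)C(=O)N1[C@H](Cc2ccccc2)COC1=O | intermediate
4 | (2S)-4-bromo-2-methylpent-4-en-1-ol | OC[C@@H](C)CC(Br)=C | intermediate
5 | ethyl 2-(triphenyl-λ5-phosphanylidene)propanoate | CCOC(=O)C(C)=P(c1ccccc1)(c1ccccc1)c1ccccc1 | starting material
6 | (2S)-4-bromo-2-methylpent-4-enal (not isolated) | O=C[C@@H](C)CC(Br)=C | intermediate
7 | ethyl (2E,4S)-6-bromo-2,4-dimethylhepta-2,6-dienoate | CCOC(=O)/C(C)=C/[C@@H](C)CC(Br)=C | intermediate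
8 | (2E,4S)-6-bromo-2,4-dimethylhepta-2,6-dien-1-ol | OC/C(C)=C/[C@@H](C)CC(Br)=C | intermediate
9 | (2E,4S)-1,6-dibromo-2,4-dimethylhepta-2,6-diene | BrC/C(C)=C/[C@@H](C)CC(Br)=C | intermediate
10 | 2,2-dimethyl-1,3-dioxolan-4-one | CC1(C)OCC(=O)O1 | starting material
11 | 5-[(2E,4S)-6-bromo-2,4-dimethylhepta-2,6-dien-1-yl]-2,2-dimethyl-1,3-dioxolan-4-one (both ring epimers) | CC1(C)OC(C/C(C)=C/[C@@H](C)CC(Br)=C)C(=O)O1 | intermediate
12 | (2RS,4E,6S)-8-bromo-4,6-dimethylnona-4,8-diene-1,2-diol | OCC(O)C/C(C)=C/[C@@H](C)CC(Br)=C | intermediate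
13 | (2RS,4E,6S)-8-bromo-1-(tert-butyldimethylsilyloxy)-4,6-dimethylnona-4,8-dien-2-ol | CC(C)(C)[Si](C)(C)OCC(O)C/C(C)=C/[C@@H](C)CC(Br)=C | intermediate
14 | (2RS,4E,6S)-8-bromo-1-(tert-butyldimethylsilyloxy)-4,6-dimethyl-2-(triethylsilyloxy)nona-4,8-diene | CC[Si](CC)(CC)OC(CO[Si](C)(C)C(C)(C)C)C/C(C)=C/[C@@H](C)CC(Br)=C | intermediate
15 | tert-butyldimethyl(prop-2-yn-1-yloxy)silane | C#CCO[Si](C)(C)C(C)(C)C | starting material
16 | (2RS,4E,6S)-1,11-bis(tert-butyldimethylsilyloxy)-4,6-dimethyl-8-methylidene-2-(triethylsilyloxy)undec-4-en-9-yne | CC[Si](CC)(CC)OC(CO[Si](C)(C)C(C)(C)C)C/C(C)=C/[C@@H](C)CC(=C)C#CCO[Si](C)(C)C(C)(C)C | intermediate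
17 | propanal | CCC=O | starting material
18 | (2RS,4E,6S,9E,11RS)-1-(tert-butyldimethylsilyloxy)-10-[(tert-butyldimethylsilyloxy)methyl]-4,6-dimethyl-8-methylidene-2-(triethylsilyloxy)trideca-4,9-dien-11-ol | CC[Si](CC)(CC)OC(CO[Si](C)(C)C(C)(C)C)C/C(C)=C/[C@@H](C)CC(=C)/C=C(\CO[Si](C)(C)C(C)(C)C)C(O)CC | intermediate
19 | (2RS,4E,6S,9E)-1-(tert-butyldimethylsilyloxy)-10-[(tert-butyldimethylsilyloxy)methyl]-4,6-dimethyl-8-methylidene-2-(triethylsilyloxy)trideca-4,9-dien-11-one | CC[Si](CC)(CC)OC(CO[Si](C)(C)C(C)(C)C)C/C(C)=C/[C@@H](C)CC(=C)/C=C(\CO[Si](C)(C)C(C)(C)C)C(=O)CC | intermediate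
20 | (2RS,4E,6S,9E,11S)-1-(tert-butyldimethylsilyloxy)-10-[(tert-butyldimethylsilyloxy)methyl]-4,6-dimethyl-8-methylidene-2-(triethylsilyloxy)trideca-4,9-dien-11-ol | CC[Si](CC)(CC)OC(CO[Si](C)(C)C(C)(C)C)C/C(C)=C/[C@@H](C)CC(=C)/C=C(\CO[Si](C)(C)C(C)(C)C)[C@H](CC)O | intermediate
21 | methyl (2R)-3-hydroxy-2-methylpropanoate | COC(=O)[C@H](C)CO | starting material
22 | methyl (2R)-2-methyl-3-(triethylsilyloxy)propanoate | COC(=O)[C@H](C)CO[Si](CC)(CC)CC | intermediate
23 | (2R)-2-methyl-3-(triethylsilyloxy)propanoic acid | OC(=O)[C@H](C)CO[Si](CC)(CC)CC | intermediate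
24 | ester of 20 with 23 (name in step 16) | CC[Si](CC)(CC)OC(CO[Si](C)(C)C(C)(C)C)C/C(C)=C/[C@@H](C)CC(=C)/C=C(\CO[Si](C)(C)C(C)(C)C)[C@H](CC)OC(=O)[C@H](C)CO[Si](CC)(CC)CC | intermediate
25 | seco diol (name in step 17) | OC(CO[Si](C)(C)C(C)(C)C)C/C(C)=C/[C@@H](C)CC(=C)/C=C(\CO[Si](C)(C)C(C)(C)C)[C@H](CC)OC(=O)[C@H](C)CO | intermediate
26 | seco keto-aldehyde (name in step 18; C2 labile, drawn 2R) | O=C(CO[Si](C)(C)C(C)(C)C)C/C(C)=C/[C@@H](C)CC(=C)/C=C(\CO[Si](C)(C)C(C)(C)C)[C@H](CC)OC(=O)[C@H](C)C=O | intermediate
27 | (3R,5R,7E,9S,12E,14S)-5,13-bis[(tert-butyldimethylsilyloxy)methyl]-14-ethyl-5-hydroxy-3,7,9-trimethyl-11-methylidene-1-oxacyclotetradeca-7,12-diene-2,4-dione | C=C1/C=C(\CO[Si](C)(C)C(C)(C)C)[C@H](CC)OC(=O)[C@H](C)C(=O)[C@](O)(CO[Si](C)(C)C(C)(C)C)C/C(C)=C/[C@@H](C)C1 | intermediate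
28 | (3R,5R,7E,9S,12E,14S)-14-ethyl-5-hydroxy-5,13-bis(hydroxymethyl)-3,7,9-trimethyl-11-methylidene-1-oxacyclotetradeca-7,12-diene-2,4-dione | C=C1/C=C(\CO)[C@H](CC)OC(=O)[C@H](C)C(=O)[C@](O)(CO)C/C(C)=C/[C@@H](C)C1 | target

**Step count and risks**
Total step count: 20. Longest linear sequence: 18 steps (steps 1–13 and 16–20; steps 14 and 15 make the side-chain acid).

Steps most likely to fail:

Step 19 (Proposed new method). The carbene may be held as its azolium salt by the acidic formyl ester, so that no Breslow intermediate turns over; intermolecular aldehyde coupling may outrun closure of the large ring; or the facial selectivity at the ketone may be low. The fallback makes the same C3–C4 bond reductively with known chemistry. It sets out from keto-aldehyde 26, which would be added slowly to SmI2 in THF at high dilution (ketyl-based crossed pinacol macrocyclisation, aldehyde reduced first) to give the (4R)-configured macrocyclic 3,4-diol bis-TBS ether F1, formed together with its C4 epimer and as a mixture at C2 and C3. Oxidation of the secondary C3 carbinol (SO3·pyridine, DMSO, i-Pr2NEt; the tertiary C4 carbinol cannot react) then comes back to the route at 27. C4 is under substrate control only in this variant, so the 4R isomer would have to be separated by chromatography.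

Step 18. The double oxidation may not stop cleanly at the keto-aldehyde: the enolisable formyl ester may be lost on work-up, or the C6=C7 bond may drift into conjugation with the new ketone. The fallback carries the aldehyde in masked form and sets out from alcohol 20. Commercial methyl 3,3-dimethoxy-2-methylpropanoate would be saponified (LiOH) to 3,3-dimethoxy-2-methylpropanoic acid F2, which is esterified with 20 (carbodiimide, 4-(dimethylamino)pyridine) to the acetal ester F3. Methanolysis of the single triethylsilyl ether (pyridinium p-toluenesulfonate, MeOH) would give the hydroxy acetal F4, and one Dess–Martin oxidation the keto acetal F5. Mild acid hydrolysis of the dimethyl acetal (Amberlyst-15, wet acetone) releases the aldehyde last and comes back to the route at 26, directly before step 19; the C2 mixture this gives is of no consequence.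

Step 11. The reductive coupling may form the C–C bond at C11 instead of C12, or the enyne may oligomerise on nickel. The fallback assembles the diene by fragment cross-coupling and sets out from bromide 14. Methyl propiolate, propanal and MgI2 (iodo-aldol of the halo-Baylis–Hillman type) would give methyl (Z)-2-(1-hydroxypropyl)-3-iodoacrylate F6. Reduction with i-Bu2AlH gives (E)-2-(iodomethylidene)pentane-1,3-diol F7, and selective primary silylation (TBSCl, imidazole) gives (E)-1-(tert-butyldimethylsilyloxy)-2-(iodomethylidene)pentan-3-ol F8. Miyaura borylation of 14 (bis(pinacolato)diboron, PdCl2(dppf), KOAc) gives the alkenyl pinacol boronate F9, and Suzuki–Miyaura coupling of F8 with F9 (Pd(PPh3)4, K3PO4) comes back to the route at dienol 18, the 11E geometry being fixed by the iodide.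

**Further compounds**
F1 | step 19 | (4R)-macrocyclic 3,4-diol bis-TBS ether (macrolide numbering; mixture at C2 and C3) | C=C1/C=C(\CO[Si](C)(C)C(C)(C)C)[C@H](CC)OC(=O)C(C)C(O)[C@](O)(CO[Si](C)(C)C(C)(C)C)C/C(C)=C/[C@@H](C)C1
F2 | step 18 | 3,3-dimethoxy-2-methylpropanoic acid (racemic) | COC(OC)C(C)C(=O)O
F3 | step 18 | ester of 20 with F2 (acetal ester, C4 oxygen as triethylsilyl ether) | CC[Si](CC)(CC)OC(CO[Si](C)(C)C(C)(C)C)C/C(C)=C/[C@@H](C)CC(=C)/C=C(\CO[Si](C)(C)C(C)(C)C)[C@H](CC)OC(=O)C(C)C(OC)OC
F4 | step 18 | hydroxy acetal (free C4 carbinol) | OC(CO[Si](C)(C)C(C)(C)C)C/C(C)=C/[C@@H](C)CC(=C)/C=C(\CO[Si](C)(C)C(C)(C)C)[C@H](CC)OC(=O)C(C)C(OC)OC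
F5 | step 18 | keto acetal (C4 ketone, C3 dimethyl acetal) | O=C(CO[Si](C)(C)C(C)(C)C)C/C(C)=C/[C@@H](C)CC(=C)/C=C(\CO[Si](C)(C)C(C)(C)C)[C@H](CC)OC(=O)C(C)C(OC)OC
F6 | step 11 | methyl (Z)-2-(1-hydroxypropyl)-3-iodoacrylate (racemic) | I/C=C(\C(=O)OC)C(O)CC
F7 | step 11 | (E)-2-(iodomethylidene)pentane-1,3-diol (racemic) | I/C=C(\CO)C(O)CC
F8 | step 11 | (E)-1-(tert-butyldimethylsilyloxy)-2-(iodomethylidene)pentan-3-ol (racemic) | I/C=C(\CO[Si](C)(C)C(C)(C)C)C(O)CC
F9 | step 11 | alkenyl pinacol boronate from 14 | CC[Si](CC)(CC)OC(CO[Si](C)(C)C(C)(C)C)C/C(C)=C/[C@@H](C)CC(=C)B1OC(C)(C)C(C)(C)O1
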